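The route rests on disconnecting ring B (the dimethoxybenzoyl ring) at two adjacent ring carbons. C1' carries the depside carbonyl and C2' carries the CH2 of the oxopentyl chain. The methoxy group on C6', next to C1', is the feature that steers the reaction. In one operation 3,5-dimethoxybenzyne is inserted into the CH2–C(=O)OAr bond of a malonyl unit already bound to O4 of ring A. Both ortho substituents and the intact depside ester therefore appear together. The precursor is dibenzyl-protected olivetolic acid acylated on O4 by a malonic half Weinreb amide, and the amide later becomes the propyl ketone.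

Key step: step 10

Remark: olivetolic acid 1 is taken as a catalogue compound. Buying it avoids carboxylating olivetol, where attack between the two hydroxyl groups competes with attack next to the pentyl chain. The target has no stereocentre.

Step 1
Reactants: 1 olivetolic acid (2,4-dihydroxy-6-pentylbenzoic acid)
Product: 2 benzyl 2,4-dihydroxy-6-pentylbenzoate
Conditions: BnBr (1.05 equiv), KHCO3, DMF, rt
Reagents that add atoms: benzyl bromide, BrCc1ccccc1
Why: Bicarbonate ionises only the carboxylic acid, so SN2 alkylation of the carboxylate should give the benzyl ester and leave both phenols free.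

Step 2
Reactants: 2 benzyl 2,4-dihydroxy-6-pentylbenzoate
Product: 3 benzyl 4-(allyloxy)-2-hydroxy-6-pentylbenzoate
Conditions: allyl bromide (1.05 equiv), K2CO3 (1.1 equiv), acetone, reflux
Reagents that add atoms: allyl bromide, C=CCBr
Why: In this Williamson ether synthesis the C2 hydroxyl is hydrogen-bonded to the ester carbonyl and is the poorer nucleophile, so one equivalent of halide should go to the C4 hydroxyl.

Step 3
Reactants: 3 benzyl 4-(allyloxy)-2-hydroxy-6-pentylbenzoate
Product: 4 benzyl 4-(allyloxy)-2-(benzyloxy)-6-pentylbenzoate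
Conditions: BnBr (1.5 equiv), K2CO3 (2 equiv), DMF, 60 °C
Reagents that add atoms: benzyl bromide, BrCc1ccccc1
Why: With O4 blocked, a second and more forcing Williamson etherification benzylates the chelated C2 phenol, and the allyl ether and the hindered benzyl ester are inert to K2CO3 at this temperature.

Step 4
Reactants: 4 benzyl 4-(allyloxy)-2-(benzyloxy)-6-pentylbenzoate
Product: 5 benzyl 2-(benzyloxy)-4-hydroxy-6-pentylbenzoate
Conditions: Pd(PPh3)4 (5 mol %), morpholine (5 equiv), THF, rt
Reagents that add atoms: none
Why: In this Tsuji–Trost deallylation zerovalent palladium ionises the aryl allyl ether to a pi-allyl complex that morpholine intercepts, while the benzyl ether and benzyl ester are untouched.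

Step 5
Reactants: 6 Meldrum's acid (2,2-dimethyl-1,3-dioxane-4,6-dione); 7 N,O-dimethylhydroxylamine hydrochloride
Product: 9 3-[methoxy(methyl)amino]-3-oxopropanoic acid, via N,O-dimethylhydroxylamine 8 (not isolated)
Conditions: 7, Et3N (1 equiv per 7), MeCN, rt; then 6, sealed vessel, 75 °C; acidic work-up
Reagents that add atoms: none
Why: In this aminolysis of Meldrum's acid the liberated amine is about as weakly basic as an aniline and so is not lost to salt formation with the acidic CH2; it opens the activated cyclic diester at one carbonyl, and the residue collapses to acetone and the malonamic acid.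

Step 6
Reactants: 5 benzyl 2-(benzyloxy)-4-hydroxy-6-pentylbenzoate; 9 3-[methoxy(methyl)amino]-3-oxopropanoic acid
Product: 10 benzyl 2-(benzyloxy)-4-{[3-(methoxy(methyl)amino)-3-oxopropanoyl]oxy}-6-pentylbenzoate
Conditions: DCC (1.1 equiv), DMAP (5 mol %), CH2Cl2, 0 °C → rt
Reagents that add atoms: none
Why: In this Steglich esterification the C4 phenol is the only free nucleophile in 5, and low temperature with little DMAP limits base-induced breakdown of the activated aryl malonyl ester.

Step 7
Reactants: 11 3,5-dimethoxyphenol
Product: 12 3,5-dimethoxyphenyl isopropylcarbamate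
Conditions: i-PrNCO (1.2 equiv), Et3N (cat.), CH2Cl2, rt
Reagents that add atoms: isopropyl isocyanate, CC(C)N=C=O
Why: Base-catalysed addition of the phenol to the isocyanate (carbamoylation) installs a strong directing group that can later be removed under mild conditions.

Step 8
Reactants: 12 3,5-dimethoxyphenyl isopropylcarbamate
Product: 16 3,5-dimethoxy-2-(trimethylsilyl)phenyl isopropylcarbamate, via N-silyl carbamate 13 (not isolated), via aryllithium 14 (not isolated), via bis-silyl carbamate 15 (not isolated)
Conditions: TBSOTf, TMEDA, Et2O, 0 °C → rt; n-BuLi (2 equiv), TMEDA, −78 °C; TMSCl, −78 °C → rt; aq NaHSO4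
Reagents that add atoms: chlorotrimethylsilane, C[Si](C)(C)Cl (TBSOTf, CC(C)(C)[Si](C)(C)OS(=O)(=O)C(F)(F)F, and n-BuLi, [Li]CCCC, leave atoms only in the transient compounds 13–15)
Why: In this directed ortho-metalation, transient N-silylation masks the NH and lithiation occurs at C2 between the carbamate and a methoxy group (C2 and C6 are equivalent by symmetry); TMSCl then traps the aryllithium and the acidic work-up removes the N-silyl group.

Step 9
Reactants: 16 3,5-dimethoxy-2-(trimethylsilyl)phenyl isopropylcarbamate
Product: 18 3,5-dimethoxy-2-(trimethylsilyl)phenyl trifluoromethanesulfonate, via silyl phenol 17 (not isolated)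
Conditions: DBU (1.5 equiv), Et2NH (1.2 equiv), MeCN, 40 °C; then PhNTf2 (1.5 equiv), rt
Reagents that add atoms: N-phenylbis(trifluoromethanesulfonimide), O=S(=O)(N(c1ccccc1)S(=O)(=O)C(F)(F)F)C(F)(F)F
Why: DBU triggers E1cB cleavage of the secondary carbamate and diethylamine scavenges the isocyanate; O-sulfonylation of the phenoxide in the same flask avoids handling the electron-rich silyl phenol, which is prone to protodesilylation.

Step 10
Reactants: 10 benzyl 2-(benzyloxy)-4-{[3-(methoxy(methyl)amino)-3-oxopropanoyl]oxy}-6-pentylbenzoate; 18 3,5-dimethoxy-2-(trimethylsilyl)phenyl trifluoromethanesulfonate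
Product: 21 benzyl 2-(benzyloxy)-4-{[2,4-dimethoxy-6-(2-(methoxy(methyl)amino)-2-oxoethyl)benzoyl]oxy}-6-pentylbenzoate, via 3,5-dimethoxybenzyne 19 (not isolated), via benzocyclobutene alkoxide 20 (not isolated)
Conditions: KF (3 equiv), 18-crown-6 (3 equiv), THF, rt; 18 (1.5 equiv) added over 2 h
Reagents that add atoms: none
Why: Proposed new method: fluoride removes the silyl group of 18 and triflate departs to give aryne 19, while the same base keeps a small amount of 10 as its enolate, whose carbon bonds to the aryne carbon meta to the flanking methoxy group (future C2') so that the charge builds up on the carbon next to that methoxy group (future C1'), where the C–O dipole stabilises it. The carbanion then closes on the aryl ester carbonyl in a 4-exo-trig mode to alkoxide 20, whose strained four-membered ring breaks at the bond between the former carbonyl carbon and the amide-bearing CH, so that no ring is retained, the ester ends up on C1', and the amide enolate on the C2' side chain takes a proton from fresh 10 to carry the chain. The closest known reaction type is aryne acyl-alkylation, the insertion of arynes into the C–C bond of beta-keto esters and of symmetrical dialkyl malonates (the latter with KF and 18-crown-6 at room temperature), whereas an unsymmetrical malonyl unit made of an aryl ester and a Weinreb amide has not been used. Two selectivities are required: the site of attack on the aryne, which the C6' methoxy group secures through the well-established bias of 3-alkoxyarynes, and the choice of carbonyl, which is secured because a phenol-derived ester is far more electrophilic than an N-methoxy amide. If 20 were to expel ring A aryloxide instead, the strained amide-substituted benzocyclobutenone formed would be reopened by that aryloxide to the same enolate, so both modes of collapse converge as long as slow addition keeps the aryne scarce. Product 21 has no stereocentre (the two in 20 vanish on ring opening), and O2 of ring A has to be benzylated because a free salicylate hydroxyl would itself add to the aryne and cyclise onto the ester.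

Step 11
Reactants: 21 benzyl 2-(benzyloxy)-4-{[2,4-dimethoxy-6-(2-(methoxy(methyl)amino)-2-oxoethyl)benzoyl]oxy}-6-pentylbenzoate
Product: 23 benzyl 2-(benzyloxy)-4-{[2,4-dimethoxy-6-(2-oxopentyl)benzoyl]oxy}-6-pentylbenzoate, via magnesium chelate 22 (not isolated)
Conditions: n-PrMgBr (1.5 equiv), THF, −78 → −20 °C; cold 1 M HCl quench
Reagents that add atoms: propylmagnesium bromide, CCC[Mg]Br
Why: In this Weinreb ketone synthesis the Grignard reagent adds once to the unhindered N-methoxy-N-methyl amide to give the five-membered chelate 22, which holds until the cold acidic quench, whereas both ester carbonyls lie between two ortho substituents and should be too shielded to react at this temperature.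

Step 12
Reactants: 23 benzyl 2-(benzyloxy)-4-{[2,4-dimethoxy-6-(2-oxopentyl)benzoyl]oxy}-6-pentylbenzoate
Product: 24 4-{[2,4-dimethoxy-6-(2-oxopentyl)benzoyl]oxy}-2-hydroxy-6-pentylbenzoic acid (target)
Conditions: H2 (1 atm), 10% Pd/C, EtOAc, rt
Reagents that add atoms: none
Why: Catalytic hydrogenolysis cleaves the two benzylic C–O bonds under neutral conditions, which spare the depside ester, the ketone (not conjugated with ring B) and the salicylic acid, which decarboxylates readily.

Compound list
1 | olivetolic acid (2,4-dihydroxy-6-pentylbenzoic acid) | CCCCCc1cc(O)cc(O)c1C(=O)O | starting material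
2 | benzyl 2,4-dihydroxy-6-pentylbenzoate | CCCCCc1cc(O)cc(O)c1C(=O)OCc1ccccc1 | intermediate
3 | benzyl 4-(allyloxy)-2-hydroxy-6-pentylbenzoate | CCCCCc1cc(OCC=C)cc(O)c1C(=O)OCc1ccccc1 | intermediate
4 | benzyl 4-(allyloxy)-2-(benzyloxy)-6-pentylbenzoate | CCCCCc1cc(OCC=C)cc(OCc2ccccc2)c1C(=O)OCc1ccccc1 | intermediate
5 | benzyl 2-(benzyloxy)-4-hydroxy-6-pentylbenzoate | CCCCCc1cc(O)cc(OCc2ccccc2)c1C(=O)OCc1ccccc1 | intermediate
6 | Meldrum's acid | CC1(C)OC(=O)CC(=O)O1 | starting material
7 | N,O-dimethylhydroxylamine hydrochloride | CNOC.Cl | starting material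
8 | N,O-dimethylhydroxylamine (free base, not isolated) | CNOC | intermediate
9 | 3-[methoxy(methyl)amino]-3-oxopropanoic acid | CON(C)C(=O)CC(=O)O | intermediate
10 | benzyl 2-(benzyloxy)-4-{[3-(methoxy(methyl)amino)-3-oxopropanoyl]oxy}-6-pentylbenzoate | CCCCCc1cc(OC(=O)CC(=O)N(C)OC)cc(OCc2ccccc2)c1C(=O)OCc1ccccc1 | intermediate
11 | 3,5-dimethoxyphenol | COc1cc(O)cc(OC)c1 | starting material
12 | 3,5-dimethoxyphenyl isopropylcarbamate | COc1cc(OC)cc(OC(=O)NC(C)C)c1 | intermediate
13 | 3,5-dimethoxyphenyl N-(tert-butyldimethylsilyl)-N-isopropylcarbamate (not isolated) | COc1cc(OC)cc(OC(=O)N(C(C)C)[Si](C)(C)C(C)(C)C)c1 | intermediate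
14 | 2-lithio derivative of 13 (not isolated) | [Li]c1c(OC)cc(OC)cc1OC(=O)N(C(C)C)[Si](C)(C)C(C)(C)C | intermediate
15 | 3,5-dimethoxy-2-(trimethylsilyl)phenyl N-(tert-butyldimethylsilyl)-N-isopropylcarbamate (not isolated) | COc1cc(OC)c([Si](C)(C)C)c(OC(=O)N(C(C)C)[Si](C)(C)C(C)(C)C)c1 | intermediate
16 | 3,5-dimethoxy-2-(trimethylsilyl)phenyl isopropylcarbamate | COc1cc(OC)c([Si](C)(C)C)c(OC(=O)NC(C)C)c1 | intermediate
17 | 3,5-dimethoxy-2-(trimethylsilyl)phenol (present as its DBU salt, not isolated) | COc1cc(O)c([Si](C)(C)C)c(OC)c1 | intermediate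
18 | 3,5-dimethoxy-2-(trimethylsilyl)phenyl trifluoromethanesulfonate | COc1cc(OC)c([Si](C)(C)C)c(OS(=O)(=O)C(F)(F)F)c1 | intermediate
19 | 3,5-dimethoxybenzyne (not isolated) | COC1=CC(OC)=CC#C1 | intermediate
20 | benzocyclobutene alkoxide from closure of C1' on the ester carbonyl (drawn as the anion, diastereomer mixture, both centres lost on ring opening, not isolated) | COc1cc(OC)c2c(c1)C(C(=O)N(C)OC)C2([O-])Oc1cc(CCCCC)c(C(=O)OCc3ccccc3)c(OCc3ccccc3)c1 | intermediate
21 | benzyl 2-(benzyloxy)-4-{[2,4-dimethoxy-6-(2-(methoxy(methyl)amino)-2-oxoethyl)benzoyl]oxy}-6-pentylbenzoate | CCCCCc1cc(OC(=O)c2c(CC(=O)N(C)OC)cc(OC)cc2OC)cc(OCc2ccccc2)c1C(=O)OCc1ccccc1 | intermediate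
22 | bromomagnesium alkoxide (chelated tetrahedral adduct of 21 and the Grignard reagent, racemic, not isolated) | CCCC(O[Mg]Br)(Cc1cc(OC)cc(OC)c1C(=O)Oc1cc(CCCCC)c(C(=O)OCc2ccccc2)c(OCc2ccccc2)c1)N(C)OC | intermediate
23 | benzyl 2-(benzyloxy)-4-{[2,4-dimethoxy-6-(2-oxopentyl)benzoyl]oxy}-6-pentylbenzoate | CCCCCc1cc(OC(=O)c2c(CC(=O)CCC)cc(OC)cc2OC)cc(OCc2ccccc2)c1C(=O)OCc1ccccc1 | intermediate
24 | 4-{[2,4-dimethoxy-6-(2-oxopentyl)benzoyl]oxy}-2-hydroxy-6-pentylbenzoic acid | CCCCCc1cc(OC(=O)c2c(CC(=O)CCC)cc(OC)cc2OC)cc(O)c1C(=O)O | target

Total step count: 12. Longest linear sequence: 8 (steps 1, 2, 3, 4, 6, 10, 11, 12).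

Steps most likely to fail

1. Step 10 (Proposed new method).
- The aryl carbanion may be quenched by proton transfer before it closes the four-membered ring, which gives plain alpha-arylation.
- A second arylation of the active methylene may follow.
- The carbanion may choose the amide carbonyl.
- The enolate of 10 may shed ring A aryloxide by an E1cB (ketene) pathway, after which the aryne would consume the aryloxide.

The fallback uses known chemistry only, sets out from 18 and returns at 21. Compound 18 is combined with dimethyl malonate under KF/18-crown-6 in THF, an established aryne insertion into a symmetrical malonate, to give methyl 2,4-dimethoxy-6-(2-methoxy-2-oxoethyl)benzoate F1. Saponification of both esters (KOH, aq EtOH, reflux) gives 2-(carboxymethyl)-4,6-dimethoxybenzoic acid F2. Ac2O in toluene closes 6,8-dimethoxyisochromane-1,3-dione F3. Amine 8, freed from 7 with Et3N in CH2Cl2, opens the anhydride at the unconjugated and less hindered CH2–C=O carbonyl to give 2,4-dimethoxy-6-{2-[methoxy(methyl)amino]-2-oxoethyl}benzoic acid F4. A mixed-anhydride depside condensation of this acid with phenol 5, using (CF3CO)2O in toluene at rt, reaches 21.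

2. Step 11.
- The Grignard reagent may deprotonate the activated benzylic CH2 instead of adding.
- It may add to the depside ester.
- The magnesium alkoxide of 22 (or the enolate) may attack the neighbouring aryl ester, so that lactonisation expels ring A and the depside bond is lost.

The fallback avoids basic organometallics, sets out from 21 and returns at 24. Cp2Zr(H)Cl in THF at rt reduces the Weinreb amide chemoselectively to the arylacetaldehyde F5. A Barbier allylation (allyl bromide, In powder, THF/H2O, rt) is run in a protic medium, so no long-lived alkoxide forms, and gives the racemic homoallylic alcohol F6. Dess–Martin periodinane with NaHCO3 in CH2Cl2 gives the allyl ketone F7. H2 over Pd/C in EtOAc then saturates the alkene and removes both benzyl groups in one operation to give 24.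

3. Step 5.
- Proton transfer between the amine and Meldrum's acid may stall the ring opening.
- The volatile amine may escape.
- The malonamic acid may decarboxylate on heating.
- The malonamic acid may be lost to the aqueous phase on work-up.

The fallback sets out from 7 and returns at 9. Acylation of 7 with methyl 3-chloro-3-oxopropanoate (Et3N, 2 equiv, CH2Cl2, 0 °C) gives methyl 3-[methoxy(methyl)amino]-3-oxopropanoate F8. This ester is saponified with LiOH in THF/H2O at 0 °C and acidified to give 9.

Further compounds
F1 | step 10 | methyl 2,4-dimethoxy-6-(2-methoxy-2-oxoethyl)benzoate | COC(=O)Cc1cc(OC)cc(OC)c1C(=O)OC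
F2 | step 10 | 2-(carboxymethyl)-4,6-dimethoxybenzoic acid | O=C(O)Cc1cc(OC)cc(OC)c1C(=O)O
F3 | step 10 | 6,8-dimethoxyisochromane-1,3-dione | COc1cc2c(c(OC)c1)C(=O)OC(=O)C2
F4 | step 10 | 2,4-dimethoxy-6-{2-[methoxy(methyl)amino]-2-oxoethyl}benzoic acid | CON(C)C(=O)Cc1cc(OC)cc(OC)c1C(=O)O
F5 | step 11 | benzyl 2-(benzyloxy)-4-{[2,4-dimethoxy-6-(2-oxoethyl)benzoyl]oxy}-6-pentylbenzoate | CCCCCc1cc(OC(=O)c2c(CC=O)cc(OC)cc2OC)cc(OCc2ccccc2)c1C(=O)OCc1ccccc1
F6 | step 11 | benzyl 2-(benzyloxy)-4-{[2-(2-hydroxypent-4-en-1-yl)-4,6-dimethoxybenzoyl]oxy}-6-pentylbenzoate (racemic) | CCCCCc1cc(OC(=O)c2c(CC(O)CC=C)cc(OC)cc2OC)cc(OCc2ccccc2)c1C(=O)OCc1ccccc1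
F7 | step 11 | benzyl 2-(benzyloxy)-4-{[2,4-dimethoxy-6-(2-oxopent-4-en-1-yl)benzoyl]oxy}-6-pentylbenzoate | CCCCCc1cc(OC(=O)c2c(CC(=O)CC=C)cc(OC)cc2OC)cc(OCc2ccccc2)c1C(=O)OCc1ccccc1
F8 | step 5 | methyl 3-[methoxy(methyl)amino]-3-oxopropanoate | COC(=O)CC(=O)N(C)OC
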